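## Retrosynthetic overview

1. The last pot cuts C3–C4 (Knoevenagel), O1–C2 (lactone) and the enol-ether C–O bond of the dihydropyranone. This gives a pentasubstituted salicylaldehyde and a tetraketide, as in the presumed polyketide pathway.
2. The tetraketide is used as its 2-pyrone, released in the flask from a keto-dioxinone through an acylketene. The keto-dioxinone comes from the dioxinone dienolate and the Weinreb amide of (R)-3-hydroxybutanoate.
3. The salicylaldehyde comes from its bis-methyl ether. The side chain is installed by aldehyde-directed ortho-lithiation and opening of (S)-propylene oxide. The aldehyde comes from 2,6-dimethoxytoluene by two methoxy-directed lithiations (MeI, then DMF).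
4. Ring order: the benzene ring is bought; then transient 2-pyrone → coumarin lactone ring → dihydropyranone, all in the final pot.
5. Both stereocentres come from the chiral pool and are never part of a bond-forming event.

Assumption: the biosynthesis is taken as union of a pentaketide salicylaldehyde with a tetraketide (Knoevenagel, lactonisation, cyclodehydration of the δ-hydroxy-β-diketone); the two 2-(2-hydroxypropyl)benzaldehydes of the route are drawn open-chain although they sit largely as their cyclic lactols (ring–chain tautomers).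

## Route

**Step 1**
Reactants: 1 2,6-dimethoxytoluene
Product: 5 2,4-dimethoxy-3,5-dimethylbenzaldehyde, via first aryllithium 2 (not isolated), via methylated arene 3 (not isolated), via second aryllithium 4 (not isolated)
Conditions: n-BuLi (1.1 eq), TMEDA, Et2O, 0 °C→rt; MeI (1.0 eq), 0 °C; n-BuLi (1.3 eq), TMEDA, rt; DMF, 0 °C; aq. HCl
Reagents that add atoms: iodomethane CI; N,N-dimethylformamide CN(C)C=O
Why: Two consecutive methoxy-directed ortho-lithiations (DoM; ring, not benzylic, metalation with n-BuLi/TMEDA): the first is capped with MeI, and in 3 the only C–H left ortho to a methoxy group is C6, so the second lithiation and DMF quench (Bouveault formylation) can only give 5.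

**Step 2**
Reactants: 5 2,4-dimethoxy-3,5-dimethylbenzaldehyde; 6 (S)-propylene oxide
Product: 9 2-[(2S)-2-hydroxypropyl]-4,6-dimethoxy-3,5-dimethylbenzaldehyde, via amino alkoxide 7 (not isolated), via ortho-lithiated amino alkoxide 8 (not isolated)
Conditions: Me2NCH2CH2N(Me)Li (from the amine + n-BuLi), THF, −20 °C; n-BuLi (3 eq), −20 °C, 12 h; CuI (10 mol%), 6 (4 eq), −40→0 °C; aq. HCl
Reagents that add atoms: none
Why: Comins-type α-amino-alkoxide-directed ortho-lithiation: the aminal formed in the flask protects the aldehyde and directs lithiation to the only remaining ring C–H, and copper-catalysed SN2 opening of the epoxide at its CH2 terminus leaves the stereocentre untouched, which fixes the (S)-carbinol.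

**Step 3**
Reactants: 9 2-[(2S)-2-hydroxypropyl]-4,6-dimethoxy-3,5-dimethylbenzaldehyde
Product: 10 2,4-dihydroxy-6-[(2S)-2-hydroxypropyl]-3,5-dimethylbenzaldehyde
Conditions: BBr3 (5 eq), CH2Cl2, −78→0 °C; H2O
Reagents that add atoms: none
Why: Lewis-acid ether cleavage (BBr3 O-demethylation) of both aryl methyl ethers; at ≤0 °C the secondary carbinol (as borate or within the lactol) is not substituted, so the (S)-centre is kept.

**Step 4**
Reactants: 11 ethyl (3R)-3-hydroxybutanoate
Product: 12 (3R)-3-hydroxy-N-methoxy-N-methylbutanamide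
Conditions: MeNH(OMe)·HCl, i-PrMgCl, THF, −20→0 °C; aq. HCl
Reagents that add atoms: N,O-dimethylhydroxylamine hydrochloride CNOC.Cl
Why: Weinreb amide formation by aminolysis of the ester with the chloromagnesium amide, which tolerates the free β-hydroxyl as its magnesium alkoxide and does not touch the (R)-centre.

**Step 5**
Reactants: 12 (3R)-3-hydroxy-N-methoxy-N-methylbutanamide; 13 2,2,6-trimethyl-4H-1,3-dioxin-4-one
Product: 15 6-[(4R)-4-hydroxy-2-oxopentyl]-2,2-dimethyl-4H-1,3-dioxin-4-one, via lithium dienolate 14 (not isolated)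
Conditions: 13 (2.2 eq), LiHMDS (2.2 eq), THF, −78 °C; then 12 (pre-treated with 1 eq LiHMDS), −78→−30 °C; aq. HCl
Reagents that add atoms: none
Why: Vinylogous (γ-selective) Claisen acylation of the dioxinone lithium dienolate by the Weinreb amide; the chelated tetrahedral adduct stops over-addition and the carbinol rides along as its lithium alkoxide, so the (R)-centre is unchanged.

**Step 6 (key step, one pot)**
Reactants: 10 2,4-dihydroxy-6-[(2S)-2-hydroxypropyl]-3,5-dimethylbenzaldehyde; 15 6-[(4R)-4-hydroxy-2-oxopentyl]-2,2-dimethyl-4H-1,3-dioxin-4-one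
Product: 19 7-hydroxy-5-[(2S)-2-hydroxypropyl]-6,8-dimethyl-3-[(2R)-2-methyl-4-oxo-3,4-dihydro-2H-pyran-6-yl]-2H-chromen-2-one, via acylketene 16 (not isolated), via pyrone 17 (not isolated), via diketone 18 (not isolated)
Conditions: 15 alone, PhMe (0.02 M), 110 °C, 1 h; then 10, piperidine/AcOH (20 mol% each), EtOH, 60 °C; then TsOH·H2O (30 mol%), rt
Reagents that add atoms: none
Why: Proposed new method: thermal retro-[4+2] of 15 expels acetone to give acylketene 16, whose ketone enol closes to the tetraketide 2-pyrone 17 (the known fate of β-keto-dioxinones); amine-catalysed Knoevenagel condensation of the nucleophilic C3 of 17 with the aldehyde of 10, attack of the ortho-phenol on the pyrone lactone carbonyl and ring opening give 18 (closest known reaction: salicylaldehyde + 4-hydroxy-6-methyl-2-pyrone → 3-acetoacetylcoumarin), and acid-catalysed cyclodehydration of its δ-hydroxy-β-diketone (6-membered hemiketal, loss of water; the known route to 2,3-dihydro-4H-pyran-4-ones) closes the last ring; no new stereocentre is formed and both carbinol C–O bonds stay intact, so (S) and (R) are carried through.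

## Compound list

1 | 2,6-dimethoxytoluene | COc1cccc(OC)c1C | starting material
2 | (2,4-dimethoxy-3-methylphenyl)lithium | [Li]c1ccc(OC)c(C)c1OC | intermediate (not isolated)
3 | 1,3-dimethoxy-2,4-dimethylbenzene | Cc1ccc(OC)c(C)c1OC | intermediate (not isolated)
4 | (2,4-dimethoxy-3,5-dimethylphenyl)lithium | Cc1cc([Li])c(OC)c(C)c1OC | intermediate (not isolated)
5 | 2,4-dimethoxy-3,5-dimethylbenzaldehyde | Cc1cc(C=O)c(OC)c(C)c1OC | intermediate
6 | (S)-propylene oxide [(2S)-2-methyloxirane] | C[C@H]1CO1 | starting material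
7 | lithium {[2-(dimethylamino)ethyl](methyl)amino}(2,4-dimethoxy-3,5-dimethylphenyl)methanolate (aminal carbon racemic) | Cc1cc(C(O[Li])N(C)CCN(C)C)c(OC)c(C)c1OC | intermediate (not isolated)
8 | lithium {[2-(dimethylamino)ethyl](methyl)amino}(2-lithio-4,6-dimethoxy-3,5-dimethylphenyl)methanolate | Cc1c([Li])c(C(O[Li])N(C)CCN(C)C)c(OC)c(C)c1OC | intermediate (not isolated)
9 | 2-[(2S)-2-hydroxypropyl]-4,6-dimethoxy-3,5-dimethylbenzaldehyde (drawn open; largely the lactol (3S)-6,8-dimethoxy-3,5,7-trimethylisochroman-1-ol) | Cc1c(C[C@H](C)O)c(C=O)c(OC)c(C)c1OC | intermediate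
10 | 2,4-dihydroxy-6-[(2S)-2-hydroxypropyl]-3,5-dimethylbenzaldehyde (drawn open; in equilibrium with its lactol) | Cc1c(C[C@H](C)O)c(C=O)c(O)c(C)c1O | intermediate
11 | ethyl (3R)-3-hydroxybutanoate | CCOC(=O)C[C@@H](C)O | starting material
12 | (3R)-3-hydroxy-N-methoxy-N-methylbutanamide | CON(C)C(=O)C[C@@H](C)O | intermediate
13 | 2,2,6-trimethyl-4H-1,3-dioxin-4-one | CC1=CC(=O)OC(C)(C)O1 | starting material
14 | lithium 2,2-dimethyl-6-methylidene-6H-1,3-dioxin-4-olate | C=C1C=C(O[Li])OC(C)(C)O1 | intermediate (not isolated)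
15 | 6-[(4R)-4-hydroxy-2-oxopentyl]-2,2-dimethyl-4H-1,3-dioxin-4-one | CC1(C)OC(=O)C=C(CC(=O)C[C@@H](C)O)O1 | intermediate
16 | (7R)-7-hydroxy-3,5-dioxooct-1-en-1-one (acylketene) | O=C=CC(=O)CC(=O)C[C@@H](C)O | intermediate (not isolated)
17 | 4-hydroxy-6-[(2R)-2-hydroxypropyl]-2H-pyran-2-one | O=c1cc(O)cc(C[C@@H](C)O)o1 | intermediate (not isolated)
18 | 7-hydroxy-3-[(5R)-5-hydroxy-3-oxohexanoyl]-5-[(2S)-2-hydroxypropyl]-6,8-dimethyl-2H-chromen-2-one | Cc1c(O)c(C)c2oc(=O)c(C(=O)CC(=O)C[C@@H](C)O)cc2c1C[C@H](C)O | intermediate (not isolated)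
19 | 7-hydroxy-5-[(2S)-2-hydroxypropyl]-6,8-dimethyl-3-[(2R)-2-methyl-4-oxo-3,4-dihydro-2H-pyran-6-yl]-2H-chromen-2-one | Cc1c(O)c(C)c2oc(=O)c(C3=CC(=O)C[C@@H](C)O3)cc2c1C[C@H](C)O | target

## Count and risks

Total: 6 steps. Longest linear sequence: 4 steps (1 → 2 → 3 → 6); the second branch is steps 4 → 5 → 6.

The three steps most likely to fail:

**Step 6.** The aldehyde of 10 is hindered, electron-rich and masked as a lactol, so the Knoevenagel stage may stall or the pyrone may give 2:1 adducts. The fallback inverts the ring order and uses an ester instead of the pyrone. It sets out from 11 and 10. The dianion of methyl acetoacetate (NaH, n-BuLi, THF, 0 °C, 3 eq) is acylated by 11 to give methyl (7R)-7-hydroxy-3,5-dioxooctanoate F1. Acid (TsOH, CH2Cl2, rt) cyclodehydrates this to methyl [(2R)-2-methyl-4-oxo-3,4-dihydro-2H-pyran-6-yl]acetate F2, so the dihydropyranone is made first. Knoevenagel condensation and lactonisation of F2 with 10 (piperidinium acetate, EtOH, 60 °C) then closes the coumarin and comes back to the route at 19.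

**Step 2.** Lithiation next to a ring methyl and opening of the epoxide by a hindered aryl metal may both be slow. The fallback changes the directing group and the oxidation level. It sets out from aryllithium 4 in the pot of step 1, which is quenched with diethylcarbamoyl chloride instead of DMF to give N,N-diethyl-2,4-dimethoxy-3,5-dimethylbenzamide F3. Amide-directed ortho-lithiation (s-BuLi, TMEDA, THF, −78 °C) and opening of 6 (BF3·OEt2) give N,N-diethyl-2-[(2S)-2-hydroxypropyl]-4,6-dimethoxy-3,5-dimethylbenzamide F4. This is lactonised (TsOH, PhMe, reflux) to (3S)-6,8-dimethoxy-3,5,7-trimethylisochroman-1-one F5. Half-reduction with DIBAL-H (CH2Cl2, −78 °C) gives the lactol, which is 9, where the route is rejoined.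

**Step 5.** The lithium alkoxide of 12 may make the amide too unreactive toward the thermally fragile dienolate. The fallback masks the carbinol. It sets out from 12, which is silylated (TBSCl, imidazole, DMF) to (3R)-3-[(tert-butyldimethylsilyl)oxy]-N-methoxy-N-methylbutanamide F6. Acylation of dienolate 14 (LiHMDS, THF, −78 °C) with F6 gives 6-[(4R)-4-[(tert-butyldimethylsilyl)oxy]-2-oxopentyl]-2,2-dimethyl-4H-1,3-dioxin-4-one F7. Desilylation (HF·pyridine, THF, 0 °C) comes back to the route at 15.

## Further compounds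

F1 | step 6 | methyl (7R)-7-hydroxy-3,5-dioxooctanoate | COC(=O)CC(=O)CC(=O)C[C@@H](C)O
F2 | step 6 | methyl [(2R)-2-methyl-4-oxo-3,4-dihydro-2H-pyran-6-yl]acetate | COC(=O)CC1=CC(=O)C[C@@H](C)O1
F3 | step 2 | N,N-diethyl-2,4-dimethoxy-3,5-dimethylbenzamide | CCN(CC)C(=O)c1cc(C)c(OC)c(C)c1OC
F4 | step 2 | N,N-diethyl-2-[(2S)-2-hydroxypropyl]-4,6-dimethoxy-3,5-dimethylbenzamide | CCN(CC)C(=O)c1c(C[C@H](C)O)c(C)c(OC)c(C)c1OC
F5 | step 2 | (3S)-6,8-dimethoxy-3,5,7-trimethylisochroman-1-one | COc1c(C)c(OC)c2c(c1C)C[C@H](C)OC2=O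
F6 | step 5 | (3R)-3-[(tert-butyldimethylsilyl)oxy]-N-methoxy-N-methylbutanamide | CON(C)C(=O)C[C@@H](C)O[Si](C)(C)C(C)(C)C
F7 | step 5 | 6-[(4R)-4-[(tert-butyldimethylsilyl)oxy]-2-oxopentyl]-2,2-dimethyl-4H-1,3-dioxin-4-one | CC1(C)OC(=O)C=C(CC(=O)C[C@@H](C)O[Si](C)(C)C(C)(C)C)O1
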